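**Strategy**

The side chain is numbered from the benzylic carbon (C1) to C16. Everything rests on disconnecting C7–C8, the bond between the methyl-bearing alkene carbon and the first CH2 of a homogeranyl unit. The key step is an iron-catalysed, hydroxyl-directed syn-carbomagnesiation: homogeranylmagnesium iodide adds across a C6≡C7 triple bond. It exploits the free C5 hydroxyl beside the C6=C7 alkene: in one operation it forges C7–C8 and sets the 6E trisubstituted alkene, while the C5 stereocentre passes through untouched and the hydroquinone ring stays masked as its bis-silyl ether. The precursor is an (R)-oct-2-en-6-yn-5-ol carrying the protected arene: an alkyne where the target has an alkene.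

Key step: step 7

Remark: CIP analysis of the target gives 5R for the carbinol carbon (O > C6 > C4 > H); but-2-ynal 4 is taken as a purchasable, volatile aldehyde that is distilled before use.

**Route**

Step 1
Reactants: 1 2,6-dimethylbenzene-1,4-diol
Product: 2 1,4-bis(tert-butyldimethylsilyloxy)-2,6-dimethylbenzene
Conditions: TBSCl (2.5 equiv), imidazole (5 equiv), DMF, 40 °C
Reagents that add atoms: tert-butyldimethylsilyl chloride, CC(C)(C)[Si](C)(C)Cl
Why: Imidazole-promoted silylation of both phenols (silyl ether protection) should give aryl silyl ethers that tolerate the organoaluminium and Grignard steps and fall to fluoride at the end.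

Step 2
Reactants: 2 1,4-bis(tert-butyldimethylsilyloxy)-2,6-dimethylbenzene
Product: 3 2-(bromomethyl)-1,4-bis(tert-butyldimethylsilyloxy)-6-methylbenzene
Conditions: NBS (1.0 equiv), AIBN (5 mol%), PhCF3, 80 °C
Reagents that add atoms: N-bromosuccinimide, O=C1CCC(=O)N1Br
Why: Wohl–Ziegler radical benzylic bromination should give one regioisomer because the two methyl groups are equivalent by symmetry, and the non-polar radical conditions with bulky silyloxy groups disfavour ring bromination.

Step 3
Reactants: 4 but-2-ynal; 5 allenylboronic acid pinacol ester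
Product: 7 (R)-hepta-1,5-diyn-4-ol, via pinacol borate ester 6 (not isolated)
Conditions: (R)-TRIP [(R)-3,3'-bis(2,4,6-triisopropylphenyl)-1,1'-binaphthyl-2,2'-diyl hydrogen phosphate] (10 mol%), 4 Å molecular sieves, toluene, −20 °C; aq. NaHCO3; careful concentration
Reagents that add atoms: none
Why: Chiral phosphoric acid-catalysed asymmetric propargylation, in which the allenylboronate adds through a closed six-membered SE2' transition state and the acid (hydrogen-bonded to a boronate oxygen and the formyl hydrogen) directs attack to the Re face of the aldehyde, setting the R carbinol that becomes C5; (R)-TRIP is the antipode expected to do this by analogy with aryl and alkenyl aldehydes, and the (S)-acid is taken instead should MTPA ester analysis show the opposite sense.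

Step 4
Reactants: 7 (R)-hepta-1,5-diyn-4-ol; 3 2-(bromomethyl)-1,4-bis(tert-butyldimethylsilyloxy)-6-methylbenzene
Product: 9 (2E,5R)-1-[2,5-bis(tert-butyldimethylsilyloxy)-3-methylphenyl]-3-methyloct-2-en-6-yn-5-ol, via alkenylalane 8 (not isolated)
Conditions: Me3Al (3.5 equiv), Cp2ZrCl2 (0.25 equiv), CH2Cl2, 0 °C to rt; then 3, Pd(PPh3)4 (5 mol%), THF, rt; aq. potassium sodium tartrate
Reagents that add atoms: trimethylaluminium, C[Al](C)C
Why: Negishi carboalumination (zirconium-catalysed syn methylalumination, much faster at the terminal than at the internal alkyne, methyl to the internal carbon) should give the E-alkenylalane, which is benzylated under zerovalent palladium catalysis with retention to fix the 2E alkene, the stereocentre being untouched.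

Step 5
Reactants: 10 thioanisole; 11 geranyl bromide
Product: 13 (E)-(4,8-dimethylnona-3,7-dien-1-yl)(phenyl)sulfane, via (phenylthio)methyllithium 12 (not isolated)
Conditions: n-BuLi, DABCO, THF, 0 °C; then 11, −78 °C to rt
Reagents that add atoms: none
Why: Lithiation of thioanisole gives a sulfur-stabilised organolithium that should displace the primary allylic bromide by SN2 at the α-carbon, adding one carbon and leaving the E alkene as it is.

Step 6
Reactants: 13 (E)-(4,8-dimethylnona-3,7-dien-1-yl)(phenyl)sulfane
Product: 15 (E)-1-iodo-4,8-dimethylnona-3,7-diene, via methylsulfonium iodide 14 (not isolated)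
Conditions: MeI (excess), NaI, DMF, 75 °C
Reagents that add atoms: iodomethane, CI; sodium iodide, [Na+].[I-] (the shared iodide pool from which the product iodide is drawn)
Why: S-methylation gives a sulfonium salt whose primary homoallylic carbon is displaced by iodide with release of thioanisole (sulfide-to-iodide exchange by SN2), conditions under which the trisubstituted alkenes are inert.

Step 7
Reactants: 15 (E)-1-iodo-4,8-dimethylnona-3,7-diene; 9 (2E,5R)-1-[2,5-bis(tert-butyldimethylsilyloxy)-3-methylphenyl]-3-methyloct-2-en-6-yn-5-ol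
Product: 18 (2E,5R,6E,10E)-1-[2,5-bis(tert-butyldimethylsilyloxy)-3-methylphenyl]-3,7,11,15-tetramethylhexadeca-2,6,10,14-tetraen-5-ol, via homogeranylmagnesium iodide 16 (not isolated), via alkenylmagnesium alkoxide 17 (not isolated)
Conditions: Mg turnings, Et2O, rt (15 to 16, 3 equiv); then 9, Fe(acac)3 (20 mol%), dppe (20 mol%), THF, −78 to 0 °C; aq. NH4Cl
Reagents that add atoms: none
Why: The first equivalent of 16 deprotonates the C5 hydroxyl, Fe(acac)3 is reduced by 16 to a low-valent alkyliron species that binds the magnesium alkoxide and inserts the C6≡C7 triple bond syn into its Fe–C bond, the homogeranyl CH2 going to the distal carbon C7 and iron to C6, and iron-to-magnesium exchange gives 17, which is protonated on work-up. The closest known reaction type is the iron-catalysed syn-carbomagnesiation of propargylic and homopropargylic alcohols with Grignard reagents. No ring is closed. No stereocentre is created: the 5R centre is carried through because no bond to it is broken, and the 6E geometry follows from syn addition, which places the new C8 trans to C5 and the methyl cis. The step needs regioselectivity (alkyl to C7), syn stereospecificity, carbometalation over hydrometalation, and reaction at the alkyne in preference to the C2=C3 alkene; the C5 alkoxide tether secures the first two and the last, and dppe with low temperature should restrain β-hydride elimination from the alkyliron.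

Step 8
Reactants: 18 (2E,5R,6E,10E)-1-[2,5-bis(tert-butyldimethylsilyloxy)-3-methylphenyl]-3,7,11,15-tetramethylhexadeca-2,6,10,14-tetraen-5-ol
Product: 19 2-[(2E,5R,6E,10E)-5-hydroxy-3,7,11,15-tetramethylhexadeca-2,6,10,14-tetraen-1-yl]-6-methylbenzene-1,4-diol
Conditions: TBAF (2.5 equiv), AcOH (2.5 equiv), degassed THF, 0 °C, under argon
Reagents that add atoms: none
Why: Fluoride-mediated desilylation driven by the Si–F bond should free both phenols, while the acetic acid buffer and exclusion of air keep the hydroquinone from oxidising and leave the allylic alcohol and the four alkenes untouched.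

**Compound list**

1 | 2,6-dimethylbenzene-1,4-diol | Cc1cc(O)cc(C)c1O | starting material
2 | 1,4-bis(tert-butyldimethylsilyloxy)-2,6-dimethylbenzene | Cc1cc(O[Si](C)(C)C(C)(C)C)cc(C)c1O[Si](C)(C)C(C)(C)C | intermediate
3 | 2-(bromomethyl)-1,4-bis(tert-butyldimethylsilyloxy)-6-methylbenzene | Cc1cc(O[Si](C)(C)C(C)(C)C)cc(CBr)c1O[Si](C)(C)C(C)(C)C | intermediate
4 | but-2-ynal | CC#CC=O | starting material
5 | allenylboronic acid pinacol ester (4,4,5,5-tetramethyl-2-(propa-1,2-dienyl)-1,3,2-dioxaborolane) | C=C=CB1OC(C)(C)C(C)(C)O1 | starting material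
6 | pinacol borate ester of (R)-hepta-1,5-diyn-4-ol | CC#C[C@H](OB1OC(C)(C)C(C)(C)O1)CC#C | intermediate
7 | (R)-hepta-1,5-diyn-4-ol | CC#C[C@H](O)CC#C | intermediate
8 | [(1E,4R)-4-(dimethylaluminiooxy)-2-methylhept-1-en-5-yn-1-yl]dimethylalane | CC#C[C@H](O[Al](C)C)C/C(C)=C/[Al](C)C | intermediate
9 | (2E,5R)-1-[2,5-bis(tert-butyldimethylsilyloxy)-3-methylphenyl]-3-methyloct-2-en-6-yn-5-ol | CC#C[C@H](O)C/C(C)=C/Cc1cc(O[Si](C)(C)C(C)(C)C)cc(C)c1O[Si](C)(C)C(C)(C)C | intermediate
10 | thioanisole | CSc1ccccc1 | starting material
11 | geranyl bromide ((E)-1-bromo-3,7-dimethylocta-2,6-diene) | CC(C)=CCC/C(C)=C/CBr | starting material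
12 | (phenylthio)methyllithium | [Li]CSc1ccccc1 | intermediate
13 | (E)-(4,8-dimethylnona-3,7-dien-1-yl)(phenyl)sulfane (homogeranyl phenyl sulfide) | CC(C)=CCC/C(C)=C/CCSc1ccccc1 | intermediate
14 | (E)-(4,8-dimethylnona-3,7-dien-1-yl)(methyl)(phenyl)sulfonium iodide | CC(C)=CCC/C(C)=C/CC[S+](C)c1ccccc1.[I-] | intermediate
15 | (E)-1-iodo-4,8-dimethylnona-3,7-diene (homogeranyl iodide) | CC(C)=CCC/C(C)=C/CCI | intermediate
16 | homogeranylmagnesium iodide | CC(C)=CCC/C(C)=C/CC[Mg]I | intermediate
17 | alkenylmagnesium alkoxide from syn addition (magnesium on C6 cis to C8, iodomagnesium alkoxide on C5) | CC(C)=CCC/C(C)=C/CC/C(C)=C(\[Mg]I)[C@H](O[Mg]I)C/C(C)=C/Cc1cc(O[Si](C)(C)C(C)(C)C)cc(C)c1O[Si](C)(C)C(C)(C)C | intermediate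
18 | (2E,5R,6E,10E)-1-[2,5-bis(tert-butyldimethylsilyloxy)-3-methylphenyl]-3,7,11,15-tetramethylhexadeca-2,6,10,14-tetraen-5-ol | CC(C)=CCC/C(C)=C/CC/C(C)=C/[C@H](O)C/C(C)=C/Cc1cc(O[Si](C)(C)C(C)(C)C)cc(C)c1O[Si](C)(C)C(C)(C)C | intermediate
19 | 2-[(2E,5R,6E,10E)-5-hydroxy-3,7,11,15-tetramethylhexadeca-2,6,10,14-tetraen-1-yl]-6-methylbenzene-1,4-diol | CC(C)=CCC/C(C)=C/CC/C(C)=C/[C@H](O)C/C(C)=C/Cc1cc(O)cc(C)c1O | target

**Summary**

Total step count: 8. Longest linear sequence: 5 steps (steps 1, 2, 4, 7, 8).

**Steps most likely to fail**

Step 7. β-Hydride elimination from the alkyliron intermediate may outrun insertion, so that the alkyne is hydromagnesiated (reduced) and no C7–C8 bond forms, or the catalyst may stall on the hindered secondary alkoxide. The fallback is a stereospecific sp2–sp3 cross-coupling. It sets out from 9, which is hydrozirconated with Cp2Zr(H)Cl (3 equiv, THF, 50 °C, zirconium settling on the methyl-bearing carbon) and quenched with I2 to give (2E,5R,6E)-1-[2,5-bis(tert-butyldimethylsilyloxy)-3-methylphenyl]-7-iodo-3-methylocta-2,6-dien-5-ol F1. Iodide 15 is converted with Zn dust and LiCl in THF into homogeranylzinc iodide F2. Negishi coupling of F1 with F2 (Pd(OAc)2, SPhos, THF, rt) proceeds with retention and comes back to the route at 18.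

Step 4. Chemoselectivity between the two alkynes may be lost, or the Lewis-acidic aluminium species may methylate or ionise the electron-rich benzylic bromide before cross-coupling. The fallback reverses the polarity of the coupling. It sets out from 7, which after the same carboalumination is quenched with I2 to give (1E,4R)-1-iodo-2-methylhept-1-en-5-yn-4-ol F3. Bromide 3 is converted with Zn dust and LiCl in THF into [2,5-bis(tert-butyldimethylsilyloxy)-3-methylbenzyl]zinc bromide F4. Negishi coupling of F3 with F4 (Pd(PPh3)4, THF, rt) comes back to the route at 9.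

Step 3. Facial selectivity may be poor with a small, linear ynal, giving 7 and then 9 of insufficient enantiomeric purity. The fallback sets the stereocentre by reagent-controlled reduction instead of by C–C bond formation. It sets out from 9 of low enantiomeric purity, which is oxidised with Dess–Martin periodinane buffered with NaHCO3 to (E)-1-[2,5-bis(tert-butyldimethylsilyloxy)-3-methylphenyl]-3-methyloct-2-en-6-yn-5-one F5, used at once to avoid alkene migration. Noyori asymmetric transfer hydrogenation of F5 with RuCl[(R,R)-TsDPEN](p-cymene) in i-PrOH at rt is expected to return the R carbinol and comes back to the route at 9.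

**Further compounds**

F1 | step 7 | (2E,5R,6E)-1-[2,5-bis(tert-butyldimethylsilyloxy)-3-methylphenyl]-7-iodo-3-methylocta-2,6-dien-5-ol | I/C(C)=C/[C@H](O)C/C(C)=C/Cc1cc(O[Si](C)(C)C(C)(C)C)cc(C)c1O[Si](C)(C)C(C)(C)C
F2 | step 7 | homogeranylzinc iodide | CC(C)=CCC/C(C)=C/CC[Zn]I
F3 | step 4 | (1E,4R)-1-iodo-2-methylhept-1-en-5-yn-4-ol | CC#C[C@H](O)C/C(C)=C/I
F4 | step 4 | [2,5-bis(tert-butyldimethylsilyloxy)-3-methylbenzyl]zinc bromide | Cc1cc(O[Si](C)(C)C(C)(C)C)cc(C[Zn]Br)c1O[Si](C)(C)C(C)(C)C
F5 | step 3 | (E)-1-[2,5-bis(tert-butyldimethylsilyloxy)-3-methylphenyl]-3-methyloct-2-en-6-yn-5-one | CC#CC(=O)C/C(C)=C/Cc1cc(O[Si](C)(C)C(C)(C)C)cc(C)c1O[Si](C)(C)C(C)(C)C
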